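## The problem

The target 20 is 3-(4-amino-2-bromopyrimidin-5-yl)-7-bromo-1H-indol-4-ol, an indole joined through C3 to C5 of a pyrimidine. It has no stereocenter, so every question of control is one of position. On the indole, the hydroxyl sits on C4, peri to the heteroaryl group, and the bromine on C7, para to the hydroxyl. A 3-substituted 4-oxygenated indole is the pattern that aniline-based indole syntheses reach least directly, because they must close at the more hindered ortho carbon. On the pyrimidine, C2 carries bromine and C4 an amino group; both descend from the carbonyl carbons of a uracil and have to be told apart. The 2-bromopyrimidine is open to substitution by alkoxide, hydroxide, thiolate or amine, so it must be made late and must not meet a nucleophilic base afterwards. The two C–Br bonds forbid hydrogenolysis, dissolving metals and zerovalent palladium late in the route, and the free 4-hydroxyindole is easily oxidized, so phenol and bromopyrimidine are best completed at the end. The feature that opens the synthesis is that C4(=O), C3a and C7a, with C5, C6 and C7 between them, are the carbons of cyclohexane-1,3-dione with one carbonyl kept and the other replaced by N1, while N1–C2–C3 with its heteroaryl group is an α-aminoketone.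

## Retrosynthesis

**20 from 19.** The last cut is the O–CH3 bond of methyl ether 19. A methyl ether is chosen over an ester or a sulfonate because it survives hot POBr3 and is removed by BBr3, a reagent that carries no nucleophile able to attack C2 of the pyrimidine and whose halide matches the one already there. The forward step only has to cleave one aryl methyl ether in the presence of basic nitrogens.

**19 from 16 through 18 and 17.** The C4'–N bond is cut back to dibromide 18, the two C–Br bonds to uracil 17, and the two lactam carbonyls to the dimethoxypyrimidine 16. Carrying the pyrimidine as a 2,4-dimethoxy compound gives a neutral ring that tolerates organolithium, enolate and hydroxide chemistry. The forward sequence asks that ammonia take C4 of 18 and leave C2, the normal preference of 2,4-dihalopyrimidines. The indole N–H is left free through these steps so that no deprotection is needed once the bromopyrimidine exists.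

**16 from 14 through 15.** The N–S bond of the tosyl group and the C7–Br bond are cut. Bromine is put in by electrophilic substitution on the N-tosyl methyl ether 14 rather than on a free indole, because the sulfonyl group silences C2 and the C4 methoxy group then directs para, to C7. The C3 heteroaryl group turns the methoxy methyl toward C5 and screens the ortho position. The tosyl group is removed from 15 with hydroxide in methanol while the pyrimidine still carries methoxy groups, for which exchange with methoxide changes nothing.

**14 from 10 through 13, 12 and 11.** The benzene ring of 14 is traced to the cyclohexanone ring of 10: methyl ether to phenol 13, phenol to α-bromoketone 12, and 12 to ketone 10 by way of silyl enol ether 11. The bromine is placed on C5 through the enol ether and NBS, not with an acidic brominating agent, because hot hydrogen bromide would dealkylate the methoxypyrimidine. Elimination and tautomerization then give the phenol with oxygen fixed on C4.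

**10 from 9.** The N–S bond is cut to the N–H tetrahydroindolone 9. The sulfonyl group serves three later steps: it prevents halogenation of the pyrrole, allows a clean ketone enolate, and keeps the derived hydroxyindole stable to air.

**9 from 6 and 7 (key disconnection).** N1–C7a and C3–C3a are cut together, which opens the pyrrole ring and gives the aminoketone salt 6 and cyclohexane-1,3-dione 7; enaminone 8 lies between. Against a cut of the benzo ring or of the biaryl bond, this one sets oxygen on C4 and the heteroaryl group on C3 by the connectivity of the two components alone. Dione 7 is symmetrical, so no isomer can arise. The simplification is from a bicyclic, fully substituted pyrrole to a commodity dione and a three-atom side chain on a pyrimidine. The forward reaction must make cross-condensation faster than self-condensation of the aminoketone.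

**6 from 1 and 2 through 5.** The C5'–C(=O) bond is cut. The lithiated pyrimidine 4, from bromide 1, acylates the glycine Weinreb amide 2 (as its N-magnesio salt 3) to give carbamate 5, and anhydrous acid releases 6 as a salt that cannot self-condense. Both starting materials are commercial.

## Roads not taken

**Alternative 1: benzo ring by olefin metathesis.** The cut is C5–C6 of the carbocycle. The precursor would be the pyrrole A1, which carries tosyl on nitrogen, allyl on C2, acryloyl on C3 and the dimethoxypyrimidinyl group on C4. The second-generation Grubbs catalyst would close it with loss of the two terminal methylene carbons, and the resulting dienone would tautomerize to the phenol A2. A2 is the same compound as 13 of the chosen route. The merit is real: the six-membered ring appears at the phenol oxidation level under neutral, catalytic conditions, with no enolate bromination and no hot elimination. The weak point is A1 itself. It is a pyrrole with four different substituents that must be introduced one by one with positional control, and its aryl vinyl ketone is a polymerizable Michael acceptor that has to survive until the ring closure. The allyl group can also isomerize to a propenyl group under ruthenium hydride, which would lead to the wrong ring size. Since both roads meet at 13 and share everything after it, the comparison is between six steps from 1, 2 and 7 and the assembly of A1, which cannot reasonably be shorter. The chosen plan offers a two-component ring construction in place of a lengthy pyrrole substitution sequence, and accepts two stoichiometric steps for aromatization in exchange.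

**Alternative 2: isocyanide pyrrole synthesis, then benzannulation.** The cut is C2–C3 and C3a–C7a. The anion of tosylmethyl isocyanide A4 would add to the pyrimidinyl enone A3 and close, with loss of sulfinate, to the 3-acyl-4-heteroarylpyrrole A5, whose side chain ends in a dimethyl acetal. Acid would then close the acetal carbon onto the pyrrole α-carbon and, after loss of methanol and tautomerization, give the hydroxyindole A6. The merits are that A3 comes from an aldol condensation of a heteroaryl aldehyde with a methyl ketone, that the isocyanide cycloaddition fixes acyl and heteroaryl on adjacent carbons, and that the benzo ring again arrives at the phenol level. On paper A6 and then 13 could be reached in about five steps, one fewer than in the chosen plan, and that advantage is conceded. The weak points lie in the second ring closure. The carbon that must attack is the pyrrole α-carbon next to the acyl group, the less nucleophilic of the two free α-positions, so intermolecular attack through the other one competes. The acid needed to ionize the acetal is also the reagent that dealkylates the methoxypyrimidine, and A6 is an unprotected, oxidation-prone hydroxyindole. Against the saving of one step, the chosen plan offers a ring closure in which the nucleophile (an enaminone carbon) and the electrophile (a ketone activated by the pyrimidine) are matched, and a phenol that is only ever handled as its N-sulfonyl derivative.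

**Alternative 3: Fischer indolization.** The cut is C3–C3a and N1–C2. The hydrazone from the arylhydrazine A7 and the pyrimidinylacetaldehyde A8 would rearrange under acid to the indole A9, which is the same compound as 16 of the chosen route. The ortho bromine blocks one ortho carbon, so closure is forced onto the carbon next to the methoxy group, and bromine and O-methyl arrive already in place. This is the most step-economical road: A9 could be reached in perhaps four or five steps, against nine to 16 here, with no dehydrogenation, no regioselective bromination and no sulfonyl group to put on and take off. Its weakness is concentrated in one step. The sigmatropic shift must take the hindered ortho carbon of a ring deactivated by bromine, and ortho-halogenated arylhydrazones are known to react partly at the substituted carbon with loss or migration of halogen. The ene-hydrazine carries an electron-poor heteroaryl group, which slows the rearrangement. A8 is a self-condensing arylacetaldehyde that would have to be used as an acetal or enol ether. The strong acid needed would hydrolyse the methoxypyrimidine, which is tolerable only if it runs cleanly through to 17. If that one step could be relied on, this road would be preferable. The chosen plan trades length for certainty: the position of oxygen follows from the symmetry of 7, no step depends on an indolization of doubtful course, and 13 is a branching point for congeners with other halogen patterns.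

Key step: step 3

## Route

Assumption: the target has no stereocenter; the one stereocenter that appears on the way (C5 of 12) is carried as the racemate and is destroyed in step 6.

Step 1
Reactants: 1 5-bromo-2,4-dimethoxypyrimidine; 2 tert-butyl N-{2-[methoxy(methyl)amino]-2-oxoethyl}carbamate
Product: 5 tert-butyl N-[2-(2,4-dimethoxypyrimidin-5-yl)-2-oxoethyl]carbamate, via N-chloromagnesio Weinreb amide 3 (not isolated), via (2,4-dimethoxypyrimidin-5-yl)lithium 4 (not isolated)
Conditions: 2, i-PrMgCl (1.0 equiv), THF, −20 °C; separately 1 (1.3 equiv), n-BuLi, THF, −78 °C; add 3 to 4, −78 → −20 °C; aq. NH4Cl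
Reagents that add atoms: none
Why: Bromine–lithium exchange on 1 is fast at −78 °C, and the aryllithium adds once to the Weinreb amide because the chelated tetrahedral adduct holds until the quench (Weinreb ketone synthesis). Prior removal of the carbamate N–H with i-PrMgCl keeps it from consuming the aryllithium.

Step 2
Reactants: 5 tert-butyl N-[2-(2,4-dimethoxypyrimidin-5-yl)-2-oxoethyl]carbamate
Product: 6 2-amino-1-(2,4-dimethoxypyrimidin-5-yl)ethan-1-one hydrochloride
Conditions: HCl (4 M in 1,4-dioxane), CH2Cl2, 0 °C → rt, short contact; filter the salt
Reagents that add atoms: hydrogen chloride, SMILES Cl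
Why: Acidolysis of the tert-butyl carbamate (loss of the tert-butyl cation, then decarboxylation) gives the ammonium salt, which cannot self-condense. Anhydrous acid at or below room temperature for a short time should leave the methoxypyrimidine intact, since its dealkylation by chloride needs heat.

Step 3
Reactants: 6 2-amino-1-(2,4-dimethoxypyrimidin-5-yl)ethan-1-one hydrochloride; 7 cyclohexane-1,3-dione
Product: 9 3-(2,4-dimethoxypyrimidin-5-yl)-1,5,6,7-tetrahydro-4H-indol-4-one, via enaminone 8 (not isolated)
Conditions: 7 (2 equiv), NaOAc (1.5 equiv), AcOH, 90 °C; 6 added in portions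
Reagents that add atoms: none
Why: Sodium acetate frees the amine of 6 a little at a time, and it condenses with one carbonyl of the enolized dione 7 to the vinylogous amide 8, which forms N1–C7a. The nucleophilic α-carbon of 8 then adds to the pendant ketone, forming C3–C3a, and loss of water from the carbinol aromatizes the pyrrole. The closest known reaction is the Knorr-type condensation of α-aminoketone salts with cyclohexane-1,3-diones to 3-substituted 4-oxotetrahydroindoles. The one ring that closes is the pyrrole, by 5-exo-trig attack on the ketone carbon with the enaminone double bond inside the new ring; this is the geometry of every Knorr closure, and the irreversible dehydration draws it on. No stereocenter is formed. The step needs cross-condensation to outrun dimerization of the free aminoketone to a dihydropyrazine: the amine stays largely protonated, the dione is in excess, and the pyrimidinyl ketone is a strong electrophile for the intramolecular step. Position is not in question, because the two carbonyls of 7 are equivalent, so oxygen must end on C4 and the heteroaryl group on C3.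

Step 4
Reactants: 9 3-(2,4-dimethoxypyrimidin-5-yl)-1,5,6,7-tetrahydro-4H-indol-4-one
Product: 10 3-(2,4-dimethoxypyrimidin-5-yl)-1-(4-methylbenzenesulfonyl)-1,5,6,7-tetrahydro-4H-indol-4-one
Conditions: NaH, DMF, 0 °C; TsCl, 0 °C → rt
Reagents that add atoms: 4-methylbenzenesulfonyl chloride, SMILES Cc1ccc(cc1)S(=O)(=O)Cl
Why: The pyrrole N–H of the vinylogous amide is the most acidic proton, and its sodium salt is sulfonylated on nitrogen (N-sulfonylation), as is usual for 4-oxotetrahydroindoles.

Step 5
Reactants: 10 3-(2,4-dimethoxypyrimidin-5-yl)-1-(4-methylbenzenesulfonyl)-1,5,6,7-tetrahydro-4H-indol-4-one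
Product: 12 rac-5-bromo-3-(2,4-dimethoxypyrimidin-5-yl)-1-(4-methylbenzenesulfonyl)-1,5,6,7-tetrahydro-4H-indol-4-one, via trimethylsilyl enol ether 11 (not isolated)
Conditions: LiN(SiMe3)2, Me3SiCl, THF, −78 → 0 °C; concentrate; then NBS, THF, 0 °C
Reagents that add atoms: N-bromosuccinimide, SMILES O=C1CCC(=O)N1Br
Why: Kinetic deprotonation of a vinylogous amide occurs at the α′-carbon (C5), and the silyl enol ether is brominated there by NBS under neutral conditions (enol ether halogenation), so no hydrogen bromide meets the methoxypyrimidine. The new C5 stereocenter forms as the racemate and is removed in step 6.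

Step 6
Reactants: 12 rac-5-bromo-3-(2,4-dimethoxypyrimidin-5-yl)-1-(4-methylbenzenesulfonyl)-1,5,6,7-tetrahydro-4H-indol-4-one
Product: 13 3-(2,4-dimethoxypyrimidin-5-yl)-1-(4-methylbenzenesulfonyl)-1H-indol-4-ol
Conditions: LiBr, Li2CO3, DMF, 120 °C
Reagents that add atoms: none
Why: Dehydrobromination gives the 4-oxo-4,7-dihydroindole, which tautomerizes at once to the aromatic phenol. This is the standard aromatization of N-sulfonyl 5-bromo-4-oxotetrahydroindoles, and the carbonate buffer keeps the medium from turning acidic.

Step 7
Reactants: 13 3-(2,4-dimethoxypyrimidin-5-yl)-1-(4-methylbenzenesulfonyl)-1H-indol-4-ol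
Product: 14 2,4-dimethoxy-5-[4-methoxy-1-(4-methylbenzenesulfonyl)-1H-indol-3-yl]pyrimidine
Conditions: MeI (1.5 equiv), K2CO3, DMF, rt
Reagents that add atoms: iodomethane, SMILES CI
Why: Williamson etherification of the phenoxide. At room temperature with a small excess of iodomethane, N-alkylation of the hindered methoxypyrimidine should not compete.

Step 8
Reactants: 14 2,4-dimethoxy-5-[4-methoxy-1-(4-methylbenzenesulfonyl)-1H-indol-3-yl]pyrimidine
Product: 15 5-[7-bromo-4-methoxy-1-(4-methylbenzenesulfonyl)-1H-indol-3-yl]-2,4-dimethoxypyrimidine
Conditions: NBS (1.05 equiv), MeCN, 0 °C → rt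
Reagents that add atoms: N-bromosuccinimide, SMILES O=C1CCC(=O)N1Br
Why: Electrophilic aromatic bromination with NBS in acetonitrile is para-selective for aryl methyl ethers, which here means C7. The sulfonyl group deactivates C2, and the C3 heteroaryl group forces the methoxy methyl toward C5 and screens the ortho position.

Step 9
Reactants: 15 5-[7-bromo-4-methoxy-1-(4-methylbenzenesulfonyl)-1H-indol-3-yl]-2,4-dimethoxypyrimidine
Product: 16 5-(7-bromo-4-methoxy-1H-indol-3-yl)-2,4-dimethoxypyrimidine
Conditions: KOH, MeOH/THF, 60 °C
Reagents that add atoms: none
Why: Nucleophilic desulfonylation: hydroxide or methoxide attacks sulfur and the indolide leaves, helped by the 7-bromine and the heteroaryl group. It is done at this stage because exchange of methoxide at the methoxypyrimidine is degenerate, whereas the later bromopyrimidine would not tolerate the base.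

Step 10
Reactants: 16 5-(7-bromo-4-methoxy-1H-indol-3-yl)-2,4-dimethoxypyrimidine
Product: 17 5-(7-bromo-4-methoxy-1H-indol-3-yl)pyrimidine-2,4(1H,3H)-dione
Conditions: 2 M aq. HCl, 1,4-dioxane, 90 °C
Reagents that add atoms: water, SMILES O
Why: The two methoxy groups are lactim ethers and are hydrolysed by aqueous acid through addition of water to the protonated ring and loss of methanol. The aryl methyl ether, the aryl bromide and the 3-substituted indole are stable to dilute mineral acid.

Step 11
Reactants: 17 5-(7-bromo-4-methoxy-1H-indol-3-yl)pyrimidine-2,4(1H,3H)-dione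
Product: 18 7-bromo-3-(2,4-dibromopyrimidin-5-yl)-4-methoxy-1H-indole
Conditions: POBr3, PhNMe2, toluene, 110 °C
Reagents that add atoms: phosphoryl bromide, SMILES O=P(Br)(Br)Br
Why: Deoxybromination of the lactam carbonyls: O-phosphorylation followed by addition–elimination of bromide is the standard conversion of uracils into 2,4-dihalopyrimidines. The phenol is masked as its methyl ether, and an indole N–H tolerates phosphoryl halides, as in Vilsmeier chemistry.

Step 12
Reactants: 18 7-bromo-3-(2,4-dibromopyrimidin-5-yl)-4-methoxy-1H-indole
Product: 19 2-bromo-5-(7-bromo-4-methoxy-1H-indol-3-yl)pyrimidin-4-amine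
Conditions: NH3 (0.5 M in 1,4-dioxane), sealed tube, 40 °C
Reagents that add atoms: ammonia, SMILES N
Why: Nucleophilic aromatic substitution on a 2,4-dihalopyrimidine goes first at C4, the more electrophilic carbon. The amino group then deactivates the ring, so C2–Br should remain under mild conditions.

Step 13
Reactants: 19 2-bromo-5-(7-bromo-4-methoxy-1H-indol-3-yl)pyrimidin-4-amine
Product: 20 3-(4-amino-2-bromopyrimidin-5-yl)-7-bromo-1H-indol-4-ol
Conditions: BBr3 (excess), CH2Cl2, −78 °C → rt; MeOH, aq. NaHCO3
Reagents that add atoms: none
Why: Lewis-acid cleavage of the aryl methyl ether: bromide attacks the methyl group of the boron–ether adduct. Bromide is the only nucleophile present, so any exchange at C2 of the pyrimidine is degenerate and both C–Br bonds persist; excess reagent compensates for binding to the basic nitrogens.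

## Compound list

1 | 5-bromo-2,4-dimethoxypyrimidine | COc1ncc(Br)c(OC)n1 | starting material
2 | tert-butyl N-{2-[methoxy(methyl)amino]-2-oxoethyl}carbamate | CON(C)C(=O)CNC(=O)OC(C)(C)C | starting material
3 | N-chloromagnesio derivative of 2 (magnesium carbamate, not isolated) | CON(C)C(=O)CN([Mg]Cl)C(=O)OC(C)(C)C | intermediate
4 | (2,4-dimethoxypyrimidin-5-yl)lithium (not isolated) | [Li]c1cnc(OC)nc1OC | intermediate
5 | tert-butyl N-[2-(2,4-dimethoxypyrimidin-5-yl)-2-oxoethyl]carbamate | COc1ncc(C(=O)CNC(=O)OC(C)(C)C)c(OC)n1 | intermediate
6 | 2-amino-1-(2,4-dimethoxypyrimidin-5-yl)ethan-1-one hydrochloride | NCC(=O)c1cnc(OC)nc1OC.Cl | intermediate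
7 | cyclohexane-1,3-dione | O=C1CCCC(=O)C1 | starting material
8 | 3-{[2-(2,4-dimethoxypyrimidin-5-yl)-2-oxoethyl]amino}cyclohex-2-en-1-one (not isolated) | COc1ncc(C(=O)CNC2=CC(=O)CCC2)c(OC)n1 | intermediate
9 | 3-(2,4-dimethoxypyrimidin-5-yl)-1,5,6,7-tetrahydro-4H-indol-4-one | COc1ncc(-c2c[nH]c3c2C(=O)CCC3)c(OC)n1 | intermediate
10 | 3-(2,4-dimethoxypyrimidin-5-yl)-1-(4-methylbenzenesulfonyl)-1,5,6,7-tetrahydro-4H-indol-4-one | COc1ncc(-c2cn(S(=O)(=O)c3ccc(C)cc3)c3c2C(=O)CCC3)c(OC)n1 | intermediate
11 | 3-(2,4-dimethoxypyrimidin-5-yl)-1-(4-methylbenzenesulfonyl)-4-[(trimethylsilyl)oxy]-6,7-dihydro-1H-indole (not isolated) | COc1ncc(-c2cn(S(=O)(=O)c3ccc(C)cc3)c3c2C(O[Si](C)(C)C)=CCC3)c(OC)n1 | intermediate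
12 | rac-5-bromo-3-(2,4-dimethoxypyrimidin-5-yl)-1-(4-methylbenzenesulfonyl)-1,5,6,7-tetrahydro-4H-indol-4-one (racemate) | COc1ncc(-c2cn(S(=O)(=O)c3ccc(C)cc3)c3c2C(=O)C(Br)CC3)c(OC)n1 | intermediate
13 | 3-(2,4-dimethoxypyrimidin-5-yl)-1-(4-methylbenzenesulfonyl)-1H-indol-4-ol | COc1ncc(-c2cn(S(=O)(=O)c3ccc(C)cc3)c3cccc(O)c23)c(OC)n1 | intermediate
14 | 2,4-dimethoxy-5-[4-methoxy-1-(4-methylbenzenesulfonyl)-1H-indol-3-yl]pyrimidine | COc1ncc(-c2cn(S(=O)(=O)c3ccc(C)cc3)c3cccc(OC)c23)c(OC)n1 | intermediate
15 | 5-[7-bromo-4-methoxy-1-(4-methylbenzenesulfonyl)-1H-indol-3-yl]-2,4-dimethoxypyrimidine | COc1ncc(-c2cn(S(=O)(=O)c3ccc(C)cc3)c3c(Br)ccc(OC)c23)c(OC)n1 | intermediate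
16 | 5-(7-bromo-4-methoxy-1H-indol-3-yl)-2,4-dimethoxypyrimidine | COc1ncc(-c2c[nH]c3c(Br)ccc(OC)c23)c(OC)n1 | intermediate
17 | 5-(7-bromo-4-methoxy-1H-indol-3-yl)pyrimidine-2,4(1H,3H)-dione | COc1ccc(Br)c2[nH]cc(-c3c[nH]c(=O)[nH]c3=O)c12 | intermediate
18 | 7-bromo-3-(2,4-dibromopyrimidin-5-yl)-4-methoxy-1H-indole | COc1ccc(Br)c2[nH]cc(-c3cnc(Br)nc3Br)c12 | intermediate
19 | 2-bromo-5-(7-bromo-4-methoxy-1H-indol-3-yl)pyrimidin-4-amine | COc1ccc(Br)c2[nH]cc(-c3cnc(Br)nc3N)c12 | intermediate
20 | 3-(4-amino-2-bromopyrimidin-5-yl)-7-bromo-1H-indol-4-ol | Nc1nc(Br)ncc1-c1c[nH]c2c(Br)ccc(O)c12 | target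

## Step count and risks

Total step count: 13. Longest linear sequence: 13 steps, from 1 (or 2) to 20; dione 7 enters at step 3.

**Step 3 (key step).** The liberated aminoketone may dimerize to a dihydropyrazine faster than it meets the dione, or the 4-methoxy group, activated by the neighbouring acyl group, may be hydrolysed in hot acetic acid. The fallback forms the same two bonds stepwise from a precursor that cannot self-condense. It sets out from 5 and returns at 9. Ketone 5 is reduced with NaBH4 to racemic tert-butyl N-[2-(2,4-dimethoxypyrimidin-5-yl)-2-hydroxyethyl]carbamate F1. Acid gives 2-amino-1-(2,4-dimethoxypyrimidin-5-yl)ethan-1-ol hydrochloride F2. Condensation with 7 (Et3N, toluene, azeotropic removal of water) gives 3-{[2-(2,4-dimethoxypyrimidin-5-yl)-2-hydroxyethyl]amino}cyclohex-2-en-1-one F3. Oxidation of the carbinol with Dess–Martin periodinane gives enaminone 8, which closes to 9 on warming in acetic acid.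

**Step 8.** Bromination may go ortho to the methoxy group (C5) because C7 lies next to the sulfonyl group, or a second bromine may enter. The fallback replaces electrophilic substitution by nitrogen-directed C–H borylation. It sets out from 14 and returns at 16. The tosyl group is removed (KOH, MeOH) to give 2,4-dimethoxy-5-(4-methoxy-1H-indol-3-yl)pyrimidine F4. Borylation with [Ir(OMe)(cod)]2, 4,4′-di-tert-butyl-2,2′-bipyridine and B2pin2 gives 5-[4-methoxy-2,7-bis(4,4,5,5-tetramethyl-1,3,2-dioxaborolan-2-yl)-1H-indol-3-yl]-2,4-dimethoxypyrimidine F5. Selective protodeboronation at C2 with trifluoroacetic acid at 0 °C gives 2,4-dimethoxy-5-[4-methoxy-7-(4,4,5,5-tetramethyl-1,3,2-dioxaborolan-2-yl)-1H-indol-3-yl]pyrimidine F6. Bromodeboronation with CuBr2 in aqueous methanol then gives 16.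

**Step 12.** Ammonia may attack C2 instead of C4, because C4 is flanked by the bulky indolyl group, or substitution may occur twice. The fallback fixes the position of nitrogen through the known C4 selectivity of uracil thionation. It sets out from 17 and returns at 19. P4S10 in pyridine gives 5-(7-bromo-4-methoxy-1H-indol-3-yl)-4-thioxo-3,4-dihydropyrimidin-2(1H)-one F7. Methanolic ammonia in a sealed tube gives 4-amino-5-(7-bromo-4-methoxy-1H-indol-3-yl)pyrimidin-2(1H)-one F8. POBr3 then converts the remaining lactam into the 2-bromide 19.

**Step 11.** The unprotected, electron-rich indole may oligomerize or be brominated in hot POBr3, or conversion may stop at a bromopyrimidinone. The fallback keeps the sulfonyl group through the pyrimidine chemistry. It sets out from 15 and returns at 19. Hydrolysis as in step 10 gives 5-[7-bromo-4-methoxy-1-(4-methylbenzenesulfonyl)-1H-indol-3-yl]pyrimidine-2,4(1H,3H)-dione F9. POBr3 gives 7-bromo-3-(2,4-dibromopyrimidin-5-yl)-4-methoxy-1-(4-methylbenzenesulfonyl)-1H-indole F10. Ammonia gives 2-bromo-5-[7-bromo-4-methoxy-1-(4-methylbenzenesulfonyl)-1H-indol-3-yl]pyrimidin-4-amine F11. Cs2CO3 in THF/MeOH at room temperature then removes the sulfonyl group to give 19; the price is a mild base in the presence of the bromopyrimidine, which the amino group deactivates.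

**Step 6.** At 120 °C the sulfonyl group may be lost, bromide may dealkylate the methoxypyrimidine, or substitution may compete with elimination. The fallback replaces bromide elimination by selenoxide elimination at or below room temperature. It sets out from 10 and returns at 13. The lithium enolate of 10 (LiN(SiMe3)2, THF, −78 °C) is trapped with PhSeCl to give racemic 3-(2,4-dimethoxypyrimidin-5-yl)-1-(4-methylbenzenesulfonyl)-5-(phenylselanyl)-1,5,6,7-tetrahydro-4H-indol-4-one F12. Oxidation with H2O2 in CH2Cl2/pyridine causes syn-elimination, and the dienone tautomerizes to 13.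

## Further compounds

F1 | step 3 | rac-tert-butyl N-[2-(2,4-dimethoxypyrimidin-5-yl)-2-hydroxyethyl]carbamate | COc1ncc(C(O)CNC(=O)OC(C)(C)C)c(OC)n1
F2 | step 3 | rac-2-amino-1-(2,4-dimethoxypyrimidin-5-yl)ethan-1-ol hydrochloride | NCC(O)c1cnc(OC)nc1OC.Cl
F3 | step 3 | rac-3-{[2-(2,4-dimethoxypyrimidin-5-yl)-2-hydroxyethyl]amino}cyclohex-2-en-1-one | COc1ncc(C(O)CNC2=CC(=O)CCC2)c(OC)n1
F4 | step 8 | 2,4-dimethoxy-5-(4-methoxy-1H-indol-3-yl)pyrimidine | COc1ncc(-c2c[nH]c3cccc(OC)c23)c(OC)n1
F5 | step 8 | 5-[4-methoxy-2,7-bis(4,4,5,5-tetramethyl-1,3,2-dioxaborolan-2-yl)-1H-indol-3-yl]-2,4-dimethoxypyrimidine | COc1ncc(-c2c(B3OC(C)(C)C(C)(C)O3)[nH]c3c(B4OC(C)(C)C(C)(C)O4)ccc(OC)c23)c(OC)n1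
F6 | step 8 | 2,4-dimethoxy-5-[4-methoxy-7-(4,4,5,5-tetramethyl-1,3,2-dioxaborolan-2-yl)-1H-indol-3-yl]pyrimidine | COc1ncc(-c2c[nH]c3c(B4OC(C)(C)C(C)(C)O4)ccc(OC)c23)c(OC)n1
F7 | step 12 | 5-(7-bromo-4-methoxy-1H-indol-3-yl)-4-thioxo-3,4-dihydropyrimidin-2(1H)-one | COc1ccc(Br)c2[nH]cc(-c3c[nH]c(=O)[nH]c3=S)c12
F8 | step 12 | 4-amino-5-(7-bromo-4-methoxy-1H-indol-3-yl)pyrimidin-2(1H)-one | COc1ccc(Br)c2[nH]cc(-c3c[nH]c(=O)nc3N)c12
F9 | step 11 | 5-[7-bromo-4-methoxy-1-(4-methylbenzenesulfonyl)-1H-indol-3-yl]pyrimidine-2,4(1H,3H)-dione | COc1ccc(Br)c2n(S(=O)(=O)c3ccc(C)cc3)cc(-c3c[nH]c(=O)[nH]c3=O)c12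
F10 | step 11 | 7-bromo-3-(2,4-dibromopyrimidin-5-yl)-4-methoxy-1-(4-methylbenzenesulfonyl)-1H-indole | COc1ccc(Br)c2n(S(=O)(=O)c3ccc(C)cc3)cc(-c3cnc(Br)nc3Br)c12
F11 | step 11 | 2-bromo-5-[7-bromo-4-methoxy-1-(4-methylbenzenesulfonyl)-1H-indol-3-yl]pyrimidin-4-amine | COc1ccc(Br)c2n(S(=O)(=O)c3ccc(C)cc3)cc(-c3cnc(Br)nc3N)c12
F12 | step 6 | rac-3-(2,4-dimethoxypyrimidin-5-yl)-1-(4-methylbenzenesulfonyl)-5-(phenylselanyl)-1,5,6,7-tetrahydro-4H-indol-4-one | COc1ncc(-c2cn(S(=O)(=O)c3ccc(C)cc3)c3c2C(=O)C([Se]c2ccccc2)CC3)c(OC)n1
A1 | alternative 1 | 1-[2-allyl-4-(2,4-dimethoxypyrimidin-5-yl)-1-(4-methylbenzenesulfonyl)-1H-pyrrol-3-yl]prop-2-en-1-one | C=CCc1c(C(=O)C=C)c(-c2cnc(OC)nc2OC)cn1S(=O)(=O)c1ccc(C)cc1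
A2 | alternative 1 | 3-(2,4-dimethoxypyrimidin-5-yl)-1-(4-methylbenzenesulfonyl)-1H-indol-4-ol | COc1ncc(-c2cn(S(=O)(=O)c3ccc(C)cc3)c3cccc(O)c23)c(OC)n1
A3 | alternative 2 | (E)-1-(2,4-dimethoxypyrimidin-5-yl)-6,6-dimethoxyhex-1-en-3-one | COC(OC)CCC(=O)/C=C/c1cnc(OC)nc1OC
A4 | alternative 2 | tosylmethyl isocyanide | Cc1ccc(cc1)S(=O)(=O)C[N+]#[C-]
A5 | alternative 2 | 1-[4-(2,4-dimethoxypyrimidin-5-yl)-1H-pyrrol-3-yl]-4,4-dimethoxybutan-1-one | COC(OC)CCC(=O)c1c[nH]cc1-c1cnc(OC)nc1OC
A6 | alternative 2 | 3-(2,4-dimethoxypyrimidin-5-yl)-1H-indol-4-ol | COc1ncc(-c2c[nH]c3cccc(O)c23)c(OC)n1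
A7 | alternative 3 | (2-bromo-5-methoxyphenyl)hydrazine | COc1ccc(Br)c(NN)c1
A8 | alternative 3 | 2-(2,4-dimethoxypyrimidin-5-yl)acetaldehyde | COc1ncc(CC=O)c(OC)n1
A9 | alternative 3 | 5-(7-bromo-4-methoxy-1H-indol-3-yl)-2,4-dimethoxypyrimidine | COc1ncc(-c2c[nH]c3c(Br)ccc(OC)c23)c(OC)n1
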